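**Plan**

1. Numbering (germacrane): C8 = lactone O–CH, C7 = ring fusion, C6 = ester CH, C4=C5 with C15 on C4, C1=C10 with C14 on C10, C11=C13 exo-methylene, C12 = lactone C=O.
2. Enabling feature: in the ten-membered carbocycle the C6 carbinol sits next to C7, which carries the C11=C13 methylene; this homoallylic alcohol C6(O)–C7–C11=C13 is what a [2,3]-Wittig shift of a C6–O–C13 allyl ether leaves behind.
3. Retrosynthetic cuts, in order: the C6 ester, the C15 acetate and the O8–C12 lactone bond (C12 back to CH2O); then C6–C7, which opens the carbocycle to a thirteen-membered C6–O–C13 diallylic ether; then C1–C2 (opens that ring), C8–C9 and the O–C13 bond.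
4. Forward: a (Z)-iodobutenol from 2-butyne-1,4-diol becomes the C2–C6/C15 dienol, which is etherified with a bromomethylbutenolide from dihydroxyacetone (C7, C8, C11–C13). Lactone opening, propargylation at C8 and carboalumination–iodination finish the chain. B-alkyl Suzuki coupling closes the thirteen-membered ether, the Wittig shift contracts it to the ten-membered ring, and the lactone ring closes by oxidation once the side chain is on.
5. Stereochemistry: C8 by catalyst-controlled propargylation; C6 and C7 together in the Wittig shift (ring-trans C7=C11 gives the 6,7-anti pair, C8 fixes the face through allylic 1,3-strain); the side-chain centre by Sharpless epoxidation of 2-methylprop-2-en-1-ol.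
6. Olefin geometry: C4=C5 by hydroxyl-directed anti-hydroalumination, C7=C11 from the butenolide ring, C1=C10 by syn-carboalumination.

Key step: step 14

Abbreviations: TBDPS = tert-butyldiphenylsilyl; TES = triethylsilyl; Dn = (2E)-3-{[(tert-butyldiphenylsilyl)oxy]methyl}penta-2,4-dien-1-yl; TRIP = 3,3′-bis(2,4,6-triisopropylphenyl)-1,1′-binaphthyl-2,2′-diyl hydrogen phosphate.

Remark on the chemistry: C7=C11 of ether 19 is trans in the ring (C8 anti to C13) although Z by the sequence rule (C12H2OSi outranks C13H2O–C), and the C7 descriptor changes with the oxygen substituents (S in 22 and 30, R from 31 on) while the configuration stays the same.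

Assumption: the (S)-acid of step 10 is chosen by analogy with aryl and alkenyl aldehydes; the sense is to be checked on 14 (Mosher esters) and the antipodal acid used if required.

**Route**

Step 1
Reactants: 1 2-butyne-1,4-diol
Product: 2 4-[(tert-butyldiphenylsilyl)oxy]but-2-yn-1-ol
Conditions: t-BuPh2SiCl (1 equiv), 1 (3 equiv), imidazole, DMF, 0 °C → rt
Reagents that add atoms: tert-butyl(chloro)diphenylsilane, CC(C)(C)[Si](Cl)(c1ccccc1)c1ccccc1
Why: Statistical monosilylation of a symmetrical diol used in excess; the protected oxygen becomes O15.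

Step 2
Reactants: 2 4-[(tert-butyldiphenylsilyl)oxy]but-2-yn-1-ol
Product: 4 (2Z)-4-[(tert-butyldiphenylsilyl)oxy]-3-iodobut-2-en-1-ol, via cyclic alkenylaluminate 3 (not isolated)
Conditions: NaAlH2(OCH2CH2OMe)2, THF, 0 °C; then I2, THF, −78 °C
Reagents that add atoms: iodine, II
Why: Hydroxyl-directed anti-hydroalumination of the propargylic alcohol puts hydride on C5 and aluminium on C4 in a five-membered aluminate, and iodinolysis with retention leaves iodine cis to C6, which is the ring-cis C4=C5 geometry.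

Step 3
Reactants: 4 (2Z)-4-[(tert-butyldiphenylsilyl)oxy]-3-iodobut-2-en-1-ol
Product: 5 (2E)-3-{[(tert-butyldiphenylsilyl)oxy]methyl}penta-2,4-dien-1-ol
Conditions: CH2=CHSnBu3, Pd(PPh3)4 (5 mol%), CuI (10 mol%), DMF, rt
Reagents that add atoms: tributyl(vinyl)stannane, C=C[Sn](CCCC)(CCCC)CCCC
Why: Stille coupling of the alkenyl iodide proceeds with retention of geometry and tolerates the free allylic alcohol; the vinyl group supplies C2 and C3.

Step 4
Reactants: 6 1,3-dihydroxyacetone (used as its commercial dimer)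
Product: 8 4-(hydroxymethyl)furan-2(5H)-one, via hydroxy ester 7 (not isolated)
Conditions: Ph3P=CHCO2Et, CH2Cl2, rt
Reagents that add atoms: ethyl (triphenylphosphoranylidene)acetate, CCOC(=O)C=P(c1ccccc1)(c1ccccc1)c1ccccc1
Why: Wittig olefination of the symmetrical ketone followed by lactonisation of the hydroxymethyl group cis to the ester; the lactone distinguishes the two CH2O groups on C11 (ring CH2 = C12, free CH2OH = C13).

Step 5
Reactants: 8 4-(hydroxymethyl)furan-2(5H)-one
Product: 9 4-(bromomethyl)furan-2(5H)-one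
Conditions: CBr4, PPh3, CH2Cl2, 0 °C
Reagents that add atoms: carbon tetrabromide, BrC(Br)(Br)Br
Why: Appel bromination of the primary allylic alcohol under neutral conditions that spare the butenolide.

Step 6
Reactants: 5 (2E)-3-{[(tert-butyldiphenylsilyl)oxy]methyl}penta-2,4-dien-1-ol; 9 4-(bromomethyl)furan-2(5H)-one
Product: 10 4-[(Dn-oxy)methyl]furan-2(5H)-one
Conditions: Ag2O (1.5 equiv), 4 Å molecular sieves, CH2Cl2, rt, dark
Reagents that add atoms: none
Why: Silver oxide-mediated Williamson-type etherification joins the primary allylic alcohol to the activated allylic bromide without a strong base that would enolise the butenolide; this makes the C6–O–C13 bond.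

Step 7
Reactants: 10 4-[(Dn-oxy)methyl]furan-2(5H)-one
Product: 11 (2E)-4-hydroxy-N-methoxy-N-methyl-3-[(Dn-oxy)methyl]but-2-enamide (CH2OH cis to the amide carbonyl)
Conditions: MeNH(OMe)·HCl, Me3Al, CH2Cl2, 0 °C; aqueous potassium sodium tartrate work-up; crude used at once
Reagents that add atoms: N,O-dimethylhydroxylamine hydrochloride, CNOC.Cl
Why: Weinreb aminolysis with the weakly basic aluminium amide opens the lactone at the acyl carbon, so the released CH2OH (C12) stays cis to the C8 carbonyl and the ether arm (C13) trans.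

Step 8
Reactants: 11 (2E)-4-hydroxy-N-methoxy-N-methyl-3-[(Dn-oxy)methyl]but-2-enamide
Product: 12 (2Z)-N-methoxy-N-methyl-3-[(Dn-oxy)methyl]-4-[(triethylsilyl)oxy]but-2-enamide
Conditions: Et3SiCl, imidazole, CH2Cl2, 0 °C
Reagents that add atoms: chlorotriethylsilane, CC[Si](Cl)(CC)CC
Why: Silylation of the primary alcohol blocks relactonisation and installs the O12 protecting group.

Step 9
Reactants: 12 (2Z)-N-methoxy-N-methyl-3-[(Dn-oxy)methyl]-4-[(triethylsilyl)oxy]but-2-enamide
Product: 13 (2Z)-3-[(Dn-oxy)methyl]-4-[(triethylsilyl)oxy]but-2-enal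
Conditions: i-Bu2AlH, THF, −78 °C; aqueous potassium sodium tartrate
Reagents that add atoms: none
Why: Weinreb amide reduction stops at the aldehyde through the chelated aluminium hemiaminal and leaves the olefin geometry untouched.

Step 10
Reactants: 13 (2Z)-3-[(Dn-oxy)methyl]-4-[(triethylsilyl)oxy]but-2-enal
Product: 14 (2Z,4S)-1-(Dn-oxy)-2-{[(triethylsilyl)oxy]methyl}hept-2-en-6-yn-4-ol (carbinol = C8)
Conditions: allenylboronic acid pinacol ester (1.5 equiv), (S)-TRIP (10 mol%), 4 Å molecular sieves, toluene, 0 °C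
Reagents that add atoms: allenylboronic acid pinacol ester, C=C=CB1OC(C)(C)C(C)(C)O1
Why: Chiral Brønsted acid-catalysed propargylation with the allenylboronate through a closed six-membered (SE2′) transition state gives the homopropargylic alcohol; the C8 stereocentre is set by the catalyst.

Step 11
Reactants: 14 (2Z,4S)-1-(Dn-oxy)-2-{[(triethylsilyl)oxy]methyl}hept-2-en-6-yn-4-ol
Product: 15 Dn (2Z,4S)-4-[(triethylsilyl)oxy]-2-{[(triethylsilyl)oxy]methyl}hept-2-en-6-yn-1-yl ether
Conditions: Et3SiCl, imidazole, DMAP (cat.), DMF, 0 °C → rt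
Reagents that add atoms: chlorotriethylsilane, CC[Si](Cl)(CC)CC
Why: Standard silylation of the secondary allylic alcohol gives the O8 silyl ether on which the allylic-strain control of the key step relies.

Step 12
Reactants: 15 Dn (2Z,4S)-4-[(triethylsilyl)oxy]-2-{[(triethylsilyl)oxy]methyl}hept-2-en-6-yn-1-yl ether
Product: 17 Dn (2Z,4S,6E)-7-iodo-6-methyl-4-[(triethylsilyl)oxy]-2-{[(triethylsilyl)oxy]methyl}hepta-2,6-dien-1-yl ether, via alkenylalane 16 (not isolated)
Conditions: Me3Al (3 equiv), Cp2ZrCl2 (0.3 equiv), H2O (1.5 equiv), CH2Cl2, −20 °C; then I2, THF, −20 → 0 °C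
Reagents that add atoms: trimethylaluminium, C[Al](C)C; iodine, II
Why: Zirconium-catalysed syn-carboalumination (Negishi) of the terminal alkyne puts methyl on C10 and aluminium on C1, and iodinolysis with retention gives the E iodoalkene; the alkenes and ethers should be inert at this temperature.

Step 13
Reactants: 17 Dn (2Z,4S,6E)-7-iodo-6-methyl-4-[(triethylsilyl)oxy]-2-{[(triethylsilyl)oxy]methyl}hepta-2,6-dien-1-yl ether
Product: 19 thirteen-membered diallylic ether (8S; ring O–C6–C5=C4–C3–C2–C1=C10–C9–C8–C7=C11–C13; 4-CH2OTBDPS; 10-CH3; 8-OTES; 11-CH2OTES; C1=C10 E; C4=C5 ring-cis; C7=C11 ring-trans), via B-alkyl-9-BBN 18 (not isolated)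
Conditions: 9-BBN (1.3 equiv), THF, 0 °C → rt; then syringe-pump addition to PdCl2(dppf) (10 mol%), AsPh3, Cs2CO3, DMF–THF–H2O, 50 °C, final 0.003 M
Reagents that add atoms: none
Why: 9-BBN hydroborates only the monosubstituted terminal alkene of the diene (boron on C2), and intramolecular B-alkyl Suzuki–Miyaura coupling with the alkenyl iodide under high dilution forms C1–C2 with retention of the E geometry, a known way of closing macrocycles.

Step 14
Reactants: 19 thirteen-membered diallylic ether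
Product: 22 (6R,7S,8S)-8,12-bis[(triethylsilyl)oxy]-15-[(tert-butyldiphenylsilyl)oxy]germacra-1(10)E,4E,11(13)-trien-6-ol, via C6-lithio ether 20 (not isolated), via lithium alkoxide 21 (not isolated)
Conditions: s-BuLi (1.5 equiv), THF, −78 °C, 1 h; AcOH in THF, −78 °C
Reagents that add atoms: none
Why: s-BuLi removes a C6 proton (α to oxygen, allylic to C4=C5) and the α-oxy allyllithium 20 attacks C7 through a five-centre envelope (C6, O, C13, C11, C7) while O–C13 breaks, a suprafacial [2,3]-sigmatropic Wittig shift of the kind known for the contraction of thirteen-membered diallylic ethers to germacrane homoallylic alcohols. The ten-membered carbocycle therefore closes by transannular C6–C7 bond formation inside the existing ring (ring contraction, loss of the O–C13–C11 bridge as the C6 alkoxide and the C11=C13 methylene), not by an end-to-end cyclisation. C6 and C7 are set together: the ring-trans C7=C11 olefin with the C5 vinyl group exo on the envelope gives the 6,7-anti pair (H6 and H7 trans), as E allyl ethers do in open chains. The face of C7 is fixed by C8: with H8 eclipsing C7=C11 to avoid allylic 1,3-strain with C12H2OTES, the tethered carbanion arrives on the C9 side, anti to the C8 silyloxy group, which gives the 7,8-anti pair of the target. Lithiation must occur at C6 and not at C13, C12 or C15; C6 is the least hindered O–CH2, a C13 anion would have to attack the fully substituted C4, and the silyl groups shield C12 and C15. The alkoxide 21 is protonated at −78 °C so that the C8 silyl group does not migrate to O6.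

Step 15
Reactants: 23 2-methylprop-2-en-1-ol
Product: 24 (R)-(2-methyloxiran-2-yl)methanol
Conditions: Ti(Oi-Pr)4 (5 mol%), D-(−)-diisopropyl tartrate (6 mol%), t-BuOOH, 4 Å molecular sieves, CH2Cl2, −20 °C
Reagents that add atoms: tert-butyl hydroperoxide, CC(C)(C)OO
Why: Sharpless asymmetric epoxidation; the D-(−)-tartrate directs oxygen to the face that gives the (R)-epoxy alcohol and so sets the side-chain stereocentre.

Step 16
Reactants: 24 (R)-(2-methyloxiran-2-yl)methanol
Product: 25 (R)-3-(benzyloxy)-2-methylpropane-1,2-diol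
Conditions: BnOH (excess), NaH (0.2 equiv), 60 °C
Reagents that add atoms: benzyl alcohol, OCc1ccccc1
Why: The alkoxide opens the epoxide at its unsubstituted carbon (SN2), so the quaternary centre is untouched; a prior Payne rearrangement is degenerate and leads to the same enantiomer.

Step 17
Reactants: 25 (R)-3-(benzyloxy)-2-methylpropane-1,2-diol
Product: 26 (S)-4-[(benzyloxy)methyl]-2,2,4-trimethyl-1,3-dioxolane
Conditions: Me2C(OMe)2, TsOH (cat.), acetone, rt
Reagents that add atoms: 2,2-dimethoxypropane, COC(C)(C)OC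
Why: Acid-catalysed transketalisation protects the 1,2-diol as its isopropylidene acetal.

Step 18
Reactants: 26 (S)-4-[(benzyloxy)methyl]-2,2,4-trimethyl-1,3-dioxolane
Product: 27 (S)-(2,2,4-trimethyl-1,3-dioxolan-4-yl)methanol
Conditions: H2 (1 atm), 10% Pd/C, EtOAc, rt
Reagents that add atoms: none
Why: Hydrogenolysis of the benzyl ether frees the primary alcohol and leaves the acetal intact.

Step 19
Reactants: 27 (S)-(2,2,4-trimethyl-1,3-dioxolan-4-yl)methanol
Product: 28 (R)-2,2,4-trimethyl-1,3-dioxolane-4-carboxylic acid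
Conditions: TEMPO (20 mol%), PhI(OAc)2 (2.2 equiv), MeCN–H2O (1:1), rt
Reagents that add atoms: water, O
Why: Nitroxyl-catalysed oxidation takes the primary alcohol through the aldehyde hydrate to the acid under conditions too mild to open the acetal.

Step 20
Reactants: 22 ten-membered alcohol; 28 (R)-2,2,4-trimethyl-1,3-dioxolane-4-carboxylic acid
Product: 30 (6R,7S,8S)-8,12-bis[(triethylsilyl)oxy]-15-[(tert-butyldiphenylsilyl)oxy]germacra-1(10)E,4E,11(13)-trien-6-yl (4R)-2,2,4-trimethyl-1,3-dioxolane-4-carboxylate, via mixed anhydride 29 (not isolated)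
Conditions: 28, 2,4,6-trichlorobenzoyl chloride, Et3N, THF, rt; then 22, DMAP, toluene, rt → 40 °C
Reagents that add atoms: none
Why: Yamaguchi esterification; the mixed anhydride acylates the hindered C6 hydroxyl, the only free hydroxyl, with retention at C6.

Step 21
Reactants: 30 C6 ester
Product: 31 (6R,7R,8S)-8,12-dihydroxy-15-[(tert-butyldiphenylsilyl)oxy]germacra-1(10)E,4E,11(13)-trien-6-yl (4R)-2,2,4-trimethyl-1,3-dioxolane-4-carboxylate
Conditions: HF·pyridine, pyridine, THF, 0 °C
Reagents that add atoms: none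
Why: Buffered HF·pyridine cleaves the two triethylsilyl ethers much faster than the primary tert-butyldiphenylsilyl ether and leaves the acetal and the ester alone.

Step 22
Reactants: 31 8,12-diol
Product: 34 (6R,7R,8S)-15-[(tert-butyldiphenylsilyl)oxy]-6-{[(4R)-2,2,4-trimethyl-1,3-dioxolane-4-carbonyl]oxy}germacra-1(10)E,4E,11(13)-trien-12,8-olide, via hydroxy enal 32 (not isolated), via lactol 33 (not isolated)
Conditions: MnO2 (activated, excess), CH2Cl2, rt
Reagents that add atoms: none
Why: MnO2 oxidises only the allylic primary alcohol, the C8 hydroxyl closes the lactol (5-exo-trig addition to the aldehyde) and the lactol is oxidised on to the α-methylene-γ-lactone, an established oxidative lactonisation of 2-methylene-1,4-diols; the trans ring fusion follows from C7 and C8.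

Step 23
Reactants: 34 silyl ether lactone
Product: 35 (6R,7R,8S)-15-hydroxy-6-{[(4R)-2,2,4-trimethyl-1,3-dioxolane-4-carbonyl]oxy}germacra-1(10)E,4E,11(13)-trien-12,8-olide
Conditions: Bu4NF, AcOH (1:1), THF, 0 °C → rt
Reagents that add atoms: none
Why: Acetic acid-buffered fluoride removes the primary silyl ether without conjugate addition to the methylene lactone or acyl migration.

Step 24
Reactants: 35 C15 alcohol
Product: 36 (6R,7R,8S)-15-acetoxy-6-{[(4R)-2,2,4-trimethyl-1,3-dioxolane-4-carbonyl]oxy}germacra-1(10)E,4E,11(13)-trien-12,8-olide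
Conditions: Ac2O, pyridine, DMAP (cat.), CH2Cl2, 0 °C
Reagents that add atoms: acetic anhydride, CC(=O)OC(C)=O
Why: Acetylation of the only free hydroxyl, the primary allylic C15 alcohol.

Step 25
Reactants: 36 acetonide acetate
Product: 37 (6R,7R,8S)-15-acetoxy-6-{[(2R)-2,3-dihydroxy-2-methylpropanoyl]oxy}germacra-1(10)E,4E,11(13)-trien-12,8-olide (CNP0426025.2)
Conditions: AcOH–H2O (4:1), 40 °C
Reagents that add atoms: none
Why: Mild aqueous acid hydrolyses the terminal isopropylidene acetal; the C4=C5 olefin is deactivated by two allylic acyloxy groups, which should keep transannular cyclisation slow under these conditions.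

**Compound list**

1 | 2-butyne-1,4-diol | OCC#CCO | starting material
2 | 4-[(tert-butyldiphenylsilyl)oxy]but-2-yn-1-ol | OCC#CCO[Si](c1ccccc1)(c1ccccc1)C(C)(C)C | intermediate
3 | sodium cyclic alkenylaluminate (ring O–Al–C4=C5–C6; two 2-methoxyethoxy groups on Al; CH2OTBDPS on C4), formed in situ | [Na+].COCCO[Al-]1(OCCOC)OCC=C1CO[Si](c2ccccc2)(c2ccccc2)C(C)(C)C | intermediate
4 | (2Z)-4-[(tert-butyldiphenylsilyl)oxy]-3-iodobut-2-en-1-ol | OC/C=C(I)/CO[Si](c1ccccc1)(c1ccccc1)C(C)(C)C | intermediate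
5 | (2E)-3-{[(tert-butyldiphenylsilyl)oxy]methyl}penta-2,4-dien-1-ol (Dn–OH) | C=C/C(CO[Si](c1ccccc1)(c1ccccc1)C(C)(C)C)=C\CO | intermediate
6 | 1,3-dihydroxyacetone (commercial as its dimer) | OCC(=O)CO | starting material
7 | ethyl 4-hydroxy-3-(hydroxymethyl)but-2-enoate, formed in situ | CCOC(=O)C=C(CO)CO | intermediate
8 | 4-(hydroxymethyl)furan-2(5H)-one | O=C1OCC(CO)=C1 | intermediate
9 | 4-(bromomethyl)furan-2(5H)-one | O=C1OCC(CBr)=C1 | intermediate
10 | 4-[(Dn-oxy)methyl]furan-2(5H)-one | C=C/C(CO[Si](c1ccccc1)(c1ccccc1)C(C)(C)C)=C\COCC1=CC(=O)OC1 | intermediate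
11 | (2E)-4-hydroxy-N-methoxy-N-methyl-3-[(Dn-oxy)methyl]but-2-enamide (CH2OH cis to the amide carbonyl) | C=C/C(CO[Si](c1ccccc1)(c1ccccc1)C(C)(C)C)=C\COC/C(CO)=C/C(=O)N(C)OC | intermediate
12 | (2Z)-N-methoxy-N-methyl-3-[(Dn-oxy)methyl]-4-[(triethylsilyl)oxy]but-2-enamide | C=C/C(CO[Si](c1ccccc1)(c1ccccc1)C(C)(C)C)=C\COC/C(CO[Si](CC)(CC)CC)=C/C(=O)N(C)OC | intermediate
13 | (2Z)-3-[(Dn-oxy)methyl]-4-[(triethylsilyl)oxy]but-2-enal | C=C/C(CO[Si](c1ccccc1)(c1ccccc1)C(C)(C)C)=C\COC/C(CO[Si](CC)(CC)CC)=C/C=O | intermediate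
14 | (2Z,4S)-1-(Dn-oxy)-2-{[(triethylsilyl)oxy]methyl}hept-2-en-6-yn-4-ol | C#CC[C@H](O)/C=C(CO[Si](CC)(CC)CC)/COC/C=C(CO[Si](c1ccccc1)(c1ccccc1)C(C)(C)C)\C=C | intermediate
15 | Dn (2Z,4S)-4-[(triethylsilyl)oxy]-2-{[(triethylsilyl)oxy]methyl}hept-2-en-6-yn-1-yl ether | C#CC[C@H](O[Si](CC)(CC)CC)/C=C(CO[Si](CC)(CC)CC)/COC/C=C(CO[Si](c1ccccc1)(c1ccccc1)C(C)(C)C)\C=C | intermediate
16 | (E)-alkenyl(dimethyl)alane from 15 (Al on C1, CH3 on C10), formed in situ | C[Al](C)/C=C(C)/C[C@H](O[Si](CC)(CC)CC)/C=C(CO[Si](CC)(CC)CC)/COC/C=C(CO[Si](c1ccccc1)(c1ccccc1)C(C)(C)C)\C=C | intermediate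
17 | Dn (2Z,4S,6E)-7-iodo-6-methyl-4-[(triethylsilyl)oxy]-2-{[(triethylsilyl)oxy]methyl}hepta-2,6-dien-1-yl ether | I/C=C(C)/C[C@H](O[Si](CC)(CC)CC)/C=C(CO[Si](CC)(CC)CC)/COC/C=C(CO[Si](c1ccccc1)(c1ccccc1)C(C)(C)C)\C=C | intermediate
18 | B-alkyl-9-borabicyclo[3.3.1]nonane from 17 (boron on C2), formed in situ | I/C=C(C)/C[C@H](O[Si](CC)(CC)CC)/C=C(CO[Si](CC)(CC)CC)/COC/C=C(CO[Si](c1ccccc1)(c1ccccc1)C(C)(C)C)\CCB1C2CCCC1CCC2 | intermediate
19 | thirteen-membered diallylic ether, (8S); ring O–C6–C5=C4–C3–C2–C1=C10–C9–C8–C7=C11–C13; 4-CH2OTBDPS, 10-CH3, 8-OTES, 11-CH2OTES; C1=C10 E, C4=C5 ring-cis, C7=C11 ring-trans | O1C/C=C(CO[Si](c2ccccc2)(c2ccccc2)C(C)(C)C)\CC/C=C(C)/C[C@H](O[Si](CC)(CC)CC)/C=C(CO[Si](CC)(CC)CC)/C1 | intermediate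
20 | C6-lithiated ether 19, formed in situ | O1C([Li])/C=C(CO[Si](c2ccccc2)(c2ccccc2)C(C)(C)C)\CC/C=C(C)/C[C@H](O[Si](CC)(CC)CC)/C=C(CO[Si](CC)(CC)CC)/C1 | intermediate
21 | lithium C6-alkoxide of 22, formed in situ | C=C(CO[Si](CC)(CC)CC)[C@@H]1[C@@H](O[Si](CC)(CC)CC)C/C(C)=C/CC/C(CO[Si](c2ccccc2)(c2ccccc2)C(C)(C)C)=C\[C@H]1O[Li] | intermediate
22 | (6R,7S,8S)-8,12-bis[(triethylsilyl)oxy]-15-[(tert-butyldiphenylsilyl)oxy]germacra-1(10)E,4E,11(13)-trien-6-ol | C=C(CO[Si](CC)(CC)CC)[C@@H]1[C@@H](O[Si](CC)(CC)CC)C/C(C)=C/CC/C(CO[Si](c2ccccc2)(c2ccccc2)C(C)(C)C)=C\[C@H]1O | intermediate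
23 | 2-methylprop-2-en-1-ol | C=C(C)CO | starting material
24 | (R)-(2-methyloxiran-2-yl)methanol | OC[C@]1(C)CO1 | intermediate
25 | (R)-3-(benzyloxy)-2-methylpropane-1,2-diol | OC[C@@](C)(O)COCc1ccccc1 | intermediate
26 | (S)-4-[(benzyloxy)methyl]-2,2,4-trimethyl-1,3-dioxolane | CC1(C)OC[C@](C)(COCc2ccccc2)O1 | intermediate
27 | (S)-(2,2,4-trimethyl-1,3-dioxolan-4-yl)methanol | CC1(C)OC[C@](C)(CO)O1 | intermediate
28 | (R)-2,2,4-trimethyl-1,3-dioxolane-4-carboxylic acid | CC1(C)OC[C@](C)(C(=O)O)O1 | intermediate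
29 | mixed anhydride of 28 with 2,4,6-trichlorobenzoic acid, formed in situ | CC1(C)OC[C@](C)(C(=O)OC(=O)c2c(Cl)cc(Cl)cc2Cl)O1 | intermediate
30 | (6R,7S,8S)-8,12-bis[(triethylsilyl)oxy]-15-[(tert-butyldiphenylsilyl)oxy]germacra-1(10)E,4E,11(13)-trien-6-yl (4R)-2,2,4-trimethyl-1,3-dioxolane-4-carboxylate | C=C(CO[Si](CC)(CC)CC)[C@@H]1[C@@H](O[Si](CC)(CC)CC)C/C(C)=C/CC/C(CO[Si](c2ccccc2)(c2ccccc2)C(C)(C)C)=C\[C@H]1OC(=O)[C@@]3(C)COC(C)(C)O3 | intermediate
31 | (6R,7R,8S)-8,12-dihydroxy-15-[(tert-butyldiphenylsilyl)oxy]germacra-1(10)E,4E,11(13)-trien-6-yl (4R)-2,2,4-trimethyl-1,3-dioxolane-4-carboxylate | C=C(CO)[C@@H]1[C@@H](O)C/C(C)=C/CC/C(CO[Si](c2ccccc2)(c2ccccc2)C(C)(C)C)=C\[C@H]1OC(=O)[C@@]3(C)COC(C)(C)O3 | intermediate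
32 | 8-hydroxy-12-al (enal) from 31, formed in situ | C=C(C=O)[C@@H]1[C@@H](O)C/C(C)=C/CC/C(CO[Si](c2ccccc2)(c2ccccc2)C(C)(C)C)=C\[C@H]1OC(=O)[C@@]3(C)COC(C)(C)O3 | intermediate
33 | 12,8-lactol from 32, formed in situ | C=C1C(O)O[C@H]2C/C(C)=C/CC/C(CO[Si](c3ccccc3)(c3ccccc3)C(C)(C)C)=C\[C@@H](OC(=O)[C@@]4(C)COC(C)(C)O4)[C@H]12 | intermediate
34 | (6R,7R,8S)-15-[(tert-butyldiphenylsilyl)oxy]-6-{[(4R)-2,2,4-trimethyl-1,3-dioxolane-4-carbonyl]oxy}germacra-1(10)E,4E,11(13)-trien-12,8-olide | C=C1C(=O)O[C@H]2C/C(C)=C/CC/C(CO[Si](c3ccccc3)(c3ccccc3)C(C)(C)C)=C\[C@@H](OC(=O)[C@@]4(C)COC(C)(C)O4)[C@H]12 | intermediate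
35 | (6R,7R,8S)-15-hydroxy-6-{[(4R)-2,2,4-trimethyl-1,3-dioxolane-4-carbonyl]oxy}germacra-1(10)E,4E,11(13)-trien-12,8-olide | C=C1C(=O)O[C@H]2C/C(C)=C/CC/C(CO)=C\[C@@H](OC(=O)[C@@]4(C)COC(C)(C)O4)[C@H]12 | intermediate
36 | (6R,7R,8S)-15-acetoxy-6-{[(4R)-2,2,4-trimethyl-1,3-dioxolane-4-carbonyl]oxy}germacra-1(10)E,4E,11(13)-trien-12,8-olide | C=C1C(=O)O[C@H]2C/C(C)=C/CC/C(COC(C)=O)=C\[C@@H](OC(=O)[C@@]4(C)COC(C)(C)O4)[C@H]12 | intermediate
37 | (6R,7R,8S)-15-acetoxy-6-{[(2R)-2,3-dihydroxy-2-methylpropanoyl]oxy}germacra-1(10)E,4E,11(13)-trien-12,8-olide (CNP0426025.2) | C=C1C(=O)O[C@H]2C/C(C)=C/CC/C(COC(C)=O)=C\[C@@H](OC(=O)[C@](C)(O)CO)[C@H]12 | target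

**Step count**

Total: 25 steps. Longest linear sequence: 18 steps (steps 1–3, 6–14, 20–25); steps 4–5 and 15–19 are side branches.

**Steps most likely to fail**

Step 14 (key step). What may go wrong: the C5 vinyl group takes the endo position in the envelope, so that C6 forms with the wrong configuration relative to C7. Lithiation at C13, C12 or C15 and migration of the C8 silyl group to the new alkoxide would also drain material. Fallback, setting out from 19: the rearrangement is run unchanged and its product, the 6-epimeric alcohol F1, is esterified with acid 28 under Mitsunobu conditions (PPh3, diisopropyl azodicarboxylate, toluene, 0 °C → rt). The SN2 displacement at the allylic C6 inverts that centre and the sequence comes back to the route at ester 30. C6 is then corrected in the acylation and no longer set in the rearrangement.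

Step 13. What may go wrong: intermolecular coupling (dimers, oligomers), protodeboronation of 18 and reduction of the iodide outrun closure of the thirteen-membered triene. Fallback, setting out from 17: hydroboration–oxidation (9-BBN; NaBO3·4H2O) gives primary alcohol F2, and iodination (PPh3, I2, imidazole) gives alkyl iodide F3. Zinc insertion (Zn dust, LiCl, THF, 30 °C; the alkenyl iodide should stay inert) gives alkylzinc iodide F4. Slow addition of F4 to Pd(PPh3)4 in THF (intramolecular Negishi coupling) closes the ring and comes back to the route at 19.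

Step 10. What may go wrong: the hindered β,β-disubstituted enal adds slowly, the acid catalyst interconverts the two enal geometries (which exchanges C12 and C13) and the enantioselectivity is low. Fallback, setting out from Weinreb amide 12: 3-(trimethylsilyl)prop-2-ynyllithium (from 1-(trimethylsilyl)propyne and n-BuLi, THF, −78 °C) gives enone F5. Corey–Bakshi–Shibata reduction ((R)-Me-CBS oxazaborolidine, BH3·SMe2, THF, −30 °C; alkenyl as the large group) sets C8 in silylalkyne alcohol F6. K2CO3 in MeOH at 0 °C removes the alkyne silyl group and the sequence comes back to the route at 14. C8 is then set by asymmetric ketone reduction and the enal is avoided.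

**Further compounds**

F1 | step 14 | (6S,7S,8S)-8,12-bis[(triethylsilyl)oxy]-15-[(tert-butyldiphenylsilyl)oxy]germacra-1(10)E,4E,11(13)-trien-6-ol (6-epimer of 22) | C=C(CO[Si](CC)(CC)CC)[C@@H]1[C@@H](O[Si](CC)(CC)CC)C/C(C)=C/CC/C(CO[Si](c2ccccc2)(c2ccccc2)C(C)(C)C)=C\[C@@H]1O
F2 | step 13 | primary alcohol from hydroboration–oxidation of 17 (OH on C2) | I/C=C(C)/C[C@H](O[Si](CC)(CC)CC)/C=C(CO[Si](CC)(CC)CC)/COC/C=C(CO[Si](c1ccccc1)(c1ccccc1)C(C)(C)C)\CCO
F3 | step 13 | alkyl iodide from F2 (I on C2) | I/C=C(C)/C[C@H](O[Si](CC)(CC)CC)/C=C(CO[Si](CC)(CC)CC)/COC/C=C(CO[Si](c1ccccc1)(c1ccccc1)C(C)(C)C)\CCI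
F4 | step 13 | alkylzinc iodide from F3 (Zn on C2) | I/C=C(C)/C[C@H](O[Si](CC)(CC)CC)/C=C(CO[Si](CC)(CC)CC)/COC/C=C(CO[Si](c1ccccc1)(c1ccccc1)C(C)(C)C)\CC[Zn]I
F5 | step 10 | (2Z)-1-(Dn-oxy)-2-{[(triethylsilyl)oxy]methyl}-7-(trimethylsilyl)hept-2-en-6-yn-4-one | C[Si](C)(C)C#CCC(=O)/C=C(CO[Si](CC)(CC)CC)/COC/C=C(CO[Si](c1ccccc1)(c1ccccc1)C(C)(C)C)\C=C
F6 | step 10 | (2Z,4S)-1-(Dn-oxy)-2-{[(triethylsilyl)oxy]methyl}-7-(trimethylsilyl)hept-2-en-6-yn-4-ol | C[Si](C)(C)C#CC[C@H](O)/C=C(CO[Si](CC)(CC)CC)/COC/C=C(CO[Si](c1ccccc1)(c1ccccc1)C(C)(C)C)\C=C
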